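The cyclohexene ring atoms are numbered C1' (alkene carbon bonded to C2 of the dihydrobenzofuran), C2' (=CH), C3' and C4' (carbinols), C5' and C6' (CH2). Everything rests on disconnecting this ring at C1'–C6'. Because the allylic carbinol C3' is adjacent to C2'=C1', it is carried as a ketone: in an acyclic ynone C1' is the electrophilic β-carbon, and a primary radical at C6' closes the ring by a polarity-matched 6-endo-dig addition that creates the enone C1'=C2'–C3'=O in one operation. The precursor is an open-chain iodo enynone; its hydroxypropenyl arm later becomes the dihydrobenzofuran by asymmetric allylic etherification and oxygenative aryl radical cyclization.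

Key step: step 5

Assumption: in step 9 the (Sa,Sc,Sc) hand of the phosphoramidite is taken as the one that gives the 2S ether; the mirror-image ligand would be used if the sense proves opposite.

Step 1
Reactants: 1 (R)-3-hydroxydihydrofuran-2(3H)-one
Product: 2 (R)-3-(tert-butyldimethylsilyloxy)dihydrofuran-2(3H)-one
Conditions: TBSCl, imidazole, DMF, 0 °C to rt
Reagents that add atoms: tert-butyldimethylsilyl chloride, CC(C)(C)[Si](C)(C)Cl
Why: Silyl ether formation at the only hydroxyl group puts a bulky, non-chelating group on the future C4' oxygen; the stereocentre is not touched.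

Step 2
Reactants: 2 (R)-3-(tert-butyldimethylsilyloxy)dihydrofuran-2(3H)-one
Product: 3 (R)-2-(tert-butyldimethylsilyloxy)-4-hydroxy-N-methoxy-N-methylbutanamide
Conditions: MeNH(OMe)·HCl, AlMe3, CH2Cl2, 0 °C to rt
Reagents that add atoms: N,O-dimethylhydroxylamine hydrochloride, CNOC.Cl
Why: Weinreb amidation (aminolysis of the lactone by the aluminium amide made in the flask) opens the ring at the acyl carbon and frees the primary alcohol (future C6') without touching the stereocentre.

Step 3
Reactants: 3 (R)-2-(tert-butyldimethylsilyloxy)-4-hydroxy-N-methoxy-N-methylbutanamide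
Product: 4 (R)-2-(tert-butyldimethylsilyloxy)-4-iodo-N-methoxy-N-methylbutanamide
Conditions: I2, PPh3, imidazole, CH2Cl2, 0 °C
Reagents that add atoms: iodine, II
Why: Appel-type iodination converts the primary alcohol into the radical precursor; the secondary centre is not involved.

Step 4
Reactants: 5 (E)-pent-2-en-4-yn-1-ol; 4 (R)-2-(tert-butyldimethylsilyloxy)-4-iodo-N-methoxy-N-methylbutanamide
Product: 7 (3R,7E)-3-(tert-butyldimethylsilyloxy)-9-hydroxy-1-iodonon-7-en-5-yn-4-one, via dilithiated enynol 6 (not isolated)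
Conditions: 5, n-BuLi (2 equiv per 5), THF, −78 °C; then 4, −78 to −20 °C; aq. NH4Cl
Reagents that add atoms: none
Why: Weinreb ketone synthesis: the lithium acetylide carbon acylates once at the N-methoxy-N-methyl amide, while the lithium alkoxide and the primary iodide are inert at low temperature in THF.

Step 5
Reactants: 7 (3R,7E)-3-(tert-butyldimethylsilyloxy)-9-hydroxy-1-iodonon-7-en-5-yn-4-one
Product: 8 (R)-6-(tert-butyldimethylsilyloxy)-3-[(E)-3-hydroxyprop-1-en-1-yl]cyclohex-2-en-1-one
Conditions: (Me3Si)3SiH (slow addition), AIBN, toluene (0.01 M), 80 °C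
Reagents that add atoms: none
Why: Iodine abstraction by the silyl radical gives the primary radical at C6', which adds to C1', the β-carbon of the ynone, and the resulting α-keto vinyl radical at C2' takes hydrogen from the silane to give the enone with C1'=C2' in the ring. The closest known reaction type is the intramolecular Giese addition (endo radical cyclization) of ω-iodoalkyl ynones and enones. The six-membered ring closes in the 6-endo-dig mode. No new stereocentre is formed, and C4' keeps its R configuration because it is never a radical site. The step needs 6-endo over 5-exo-dig regioselectivity and ring closure before hydrogen transfer: the C3' carbonyl polarises the alkyne so that the nucleophilic alkyl radical attacks C1' and not the α-carbon C2', the endo trajectory matches the 120° angle of attack on an alkyne, and high dilution with slow addition of the weak hydrogen donor (Me3Si)3SiH keeps reduction of the open-chain radical slow.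

Step 6
Reactants: 8 (R)-6-(tert-butyldimethylsilyloxy)-3-[(E)-3-hydroxyprop-1-en-1-yl]cyclohex-2-en-1-one
Product: 9 (1S,6R)-6-(tert-butyldimethylsilyloxy)-3-[(E)-3-hydroxyprop-1-en-1-yl]cyclohex-2-en-1-ol
Conditions: LiBH(s-Bu)3 (2.3 equiv), THF, −78 °C; aq. NH4Cl
Reagents that add atoms: none
Why: 1,2-Reduction of the β-substituted enone by the bulky borohydride should occur from the face opposite the neighbouring silyloxy group, which sets C3' as S, cis to the C4' oxygen.

Step 7
Reactants: 9 (1S,6R)-6-(tert-butyldimethylsilyloxy)-3-[(E)-3-hydroxyprop-1-en-1-yl]cyclohex-2-en-1-ol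
Product: 10 (E)-3-[(3S,4R)-4-(tert-butyldimethylsilyloxy)-3-hydroxycyclohex-1-en-1-yl]prop-2-en-1-yl methyl carbonate
Conditions: ClCO2Me (1.05 equiv), pyridine, CH2Cl2, −20 °C
Reagents that add atoms: methyl chloroformate, COC(=O)Cl
Why: Chemoselective acylation of the primary allylic alcohol over the hindered secondary one gives the allylic carbonate needed for ionisation.

Step 8
Reactants: 11 4-(3-hydroxypropyl)-2-methoxyphenol
Product: 12 4-(3-hydroxypropyl)-2-iodo-6-methoxyphenol
Conditions: I2, NaHCO3, THF/H2O, 0 °C to rt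
Reagents that add atoms: iodine, II
Why: Electrophilic aromatic iodination of the phenoxide goes to the only free position ortho to oxygen, the para position being blocked by the side chain.

Step 9
Reactants: 12 4-(3-hydroxypropyl)-2-iodo-6-methoxyphenol; 10 (E)-3-[(3S,4R)-4-(tert-butyldimethylsilyloxy)-3-hydroxycyclohex-1-en-1-yl]prop-2-en-1-yl methyl carbonate
Product: 14 (1S,6R)-6-(tert-butyldimethylsilyloxy)-3-{(1S)-1-[4-(3-hydroxypropyl)-2-iodo-6-methoxyphenoxy]prop-2-en-1-yl}cyclohex-2-en-1-ol, via lithium phenoxide 13 (not isolated)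
Conditions: 12, LiN(SiMe3)2 (1.0 equiv), THF, 0 °C; then 10, [Ir(cod)Cl]2 (2 mol%), (Sa,Sc,Sc)-O,O'-(1,1'-binaphthyl-2,2'-diyl) N,N-bis(1-phenylethyl)phosphoramidite (4 mol%, pre-activated with n-PrNH2), THF, rt
Reagents that add atoms: none
Why: Iridium-catalysed enantioselective allylic etherification: the aryloxide attacks the substituted terminus of the allyl-iridium intermediate (branched selectivity) to form the C2–O bond, and the chiral ligand sets C2 as S independently of the remote ring stereocentres.

Step 10
Reactants: 14 (1S,6R)-6-(tert-butyldimethylsilyloxy)-3-{(1S)-1-[4-(3-hydroxypropyl)-2-iodo-6-methoxyphenoxy]prop-2-en-1-yl}cyclohex-2-en-1-ol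
Product: 16 (1S,6R)-6-(tert-butyldimethylsilyloxy)-3-[(2S,3R)-3-(hydroxymethyl)-5-(3-hydroxypropyl)-7-methoxy-2,3-dihydrobenzofuran-2-yl]cyclohex-2-en-1-ol, via hydroperoxide 15 (not isolated)
Conditions: n-Bu3SnH (slow addition), dry air, toluene, rt; then PPh3
Reagents that add atoms: dioxygen, O=O
Why: Oxygenative 5-exo-trig aryl radical cyclization: the aryl radical adds to the internal vinyl carbon to form the C3–aryl bond, the primary radical is trapped by O2 and the hydroperoxide is reduced by PPh3, and a chair-like transition state with the cyclohexenyl group pseudo-equatorial should place the C3 hydroxymethyl trans to the C2 substituent (3R).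

Step 11
Reactants: 16 (1S,6R)-6-(tert-butyldimethylsilyloxy)-3-[(2S,3R)-3-(hydroxymethyl)-5-(3-hydroxypropyl)-7-methoxy-2,3-dihydrobenzofuran-2-yl]cyclohex-2-en-1-ol
Product: 17 (1R,2S)-4-[(2S,3R)-3-(hydroxymethyl)-5-(3-hydroxypropyl)-7-methoxy-2,3-dihydrobenzofuran-2-yl]cyclohex-3-ene-1,2-diol
Conditions: HF·pyridine, pyridine, THF, 0 °C to rt
Reagents that add atoms: none
Why: Fluoride-mediated desilylation under buffered conditions removes the last protecting group without touching the allylic aryl ether or any stereocentre.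

Compound list
1 | (R)-3-hydroxydihydrofuran-2(3H)-one, (R)-α-hydroxy-γ-butyrolactone | O[C@@H]1CCOC1=O | starting material
2 | (R)-3-(tert-butyldimethylsilyloxy)dihydrofuran-2(3H)-one | CC(C)(C)[Si](C)(C)O[C@@H]1CCOC1=O | intermediate
3 | (R)-2-(tert-butyldimethylsilyloxy)-4-hydroxy-N-methoxy-N-methylbutanamide | CC(C)(C)[Si](C)(C)O[C@H](CCO)C(=O)N(C)OC | intermediate
4 | (R)-2-(tert-butyldimethylsilyloxy)-4-iodo-N-methoxy-N-methylbutanamide | CC(C)(C)[Si](C)(C)O[C@H](CCI)C(=O)N(C)OC | intermediate
5 | (E)-pent-2-en-4-yn-1-ol | OC/C=C/C#C | starting material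
6 | dilithiated enynol, dilithium (E)-5-oxidopent-3-en-1-yn-1-ide (not isolated) | [Li+].[Li+].[O-]C/C=C/C#[C-] | intermediate
7 | (3R,7E)-3-(tert-butyldimethylsilyloxy)-9-hydroxy-1-iodonon-7-en-5-yn-4-one | CC(C)(C)[Si](C)(C)O[C@H](CCI)C(=O)C#C/C=C/CO | intermediate
8 | (R)-6-(tert-butyldimethylsilyloxy)-3-[(E)-3-hydroxyprop-1-en-1-yl]cyclohex-2-en-1-one | CC(C)(C)[Si](C)(C)O[C@@H]1CCC(/C=C/CO)=CC1=O | intermediate
9 | (1S,6R)-6-(tert-butyldimethylsilyloxy)-3-[(E)-3-hydroxyprop-1-en-1-yl]cyclohex-2-en-1-ol | OC/C=C/C1=C[C@H](O)[C@H](O[Si](C)(C)C(C)(C)C)CC1 | intermediate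
10 | (E)-3-[(3S,4R)-4-(tert-butyldimethylsilyloxy)-3-hydroxycyclohex-1-en-1-yl]prop-2-en-1-yl methyl carbonate | COC(=O)OC/C=C/C1=C[C@H](O)[C@H](O[Si](C)(C)C(C)(C)C)CC1 | intermediate
11 | 4-(3-hydroxypropyl)-2-methoxyphenol, dihydroconiferyl alcohol | COc1cc(CCCO)ccc1O | starting material
12 | 4-(3-hydroxypropyl)-2-iodo-6-methoxyphenol | COc1cc(CCCO)cc(I)c1O | intermediate
13 | lithium 4-(3-hydroxypropyl)-2-iodo-6-methoxyphenoxide (not isolated) | [Li+].COc1cc(CCCO)cc(I)c1[O-] | intermediate
14 | (1S,6R)-6-(tert-butyldimethylsilyloxy)-3-{(1S)-1-[4-(3-hydroxypropyl)-2-iodo-6-methoxyphenoxy]prop-2-en-1-yl}cyclohex-2-en-1-ol | COc1cc(CCCO)cc(I)c1O[C@H](C1=C[C@H](O)[C@H](O[Si](C)(C)C(C)(C)C)CC1)C=C | intermediate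
15 | (1S,6R)-6-(tert-butyldimethylsilyloxy)-3-[(2S,3R)-3-(hydroperoxymethyl)-5-(3-hydroxypropyl)-7-methoxy-2,3-dihydrobenzofuran-2-yl]cyclohex-2-en-1-ol (not isolated) | COc1cc(CCCO)cc2c1O[C@H](C1=C[C@H](O)[C@H](O[Si](C)(C)C(C)(C)C)CC1)[C@H]2COO | intermediate
16 | (1S,6R)-6-(tert-butyldimethylsilyloxy)-3-[(2S,3R)-3-(hydroxymethyl)-5-(3-hydroxypropyl)-7-methoxy-2,3-dihydrobenzofuran-2-yl]cyclohex-2-en-1-ol | COc1cc(CCCO)cc2c1O[C@H](C1=C[C@H](O)[C@H](O[Si](C)(C)C(C)(C)C)CC1)[C@H]2CO | intermediate
17 | (1R,2S)-4-[(2S,3R)-3-(hydroxymethyl)-5-(3-hydroxypropyl)-7-methoxy-2,3-dihydrobenzofuran-2-yl]cyclohex-3-ene-1,2-diol | COc1cc(CCCO)cc2c1O[C@H](C1=C[C@H](O)[C@H](O)CC1)[C@H]2CO | target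

Total step count: 11. Longest linear sequence: 10 steps (1 to 17 through steps 1–7, 9, 10 and 11).

Steps most likely to fail

Step 5. What may go wrong is hydrogen transfer to the open-chain C6' radical before ring closure, or exo closure at C2'. The fallback sets out from 7 and comes back at 8. Conjugate hydroiodination of the ynone (NaI, AcOH, rt, anti addition) should give the (3R,5Z,7E)-β-iodo dienone F1, in which the vinyl iodide at C1' and the acyl group are cis. An intramolecular nickel-catalysed reductive cross-electrophile coupling of this vinyl iodide with the primary alkyl iodide (NiBr2·glyme, 4,4'-di-tert-butyl-2,2'-bipyridine, Mn powder, DMA, rt) would then form the same C1'–C6' bond and deliver 8.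

Step 9. What may go wrong is attack of the doubly ortho-substituted aryloxide at the unsubstituted allyl terminus (linear ether), or slow ionisation of the dienyl carbonate. The fallback sets out from 9 and 12 and comes back at 16. A Larock heteroannulation (Pd(OAc)2, NaHCO3, n-Bu4NCl, DMF, 80 °C) joins the two partners in one operation: the arylpalladium iodide adds to the hydroxymethyl-bearing diene terminus (C3) and the phenoxide captures the allylpalladium unit at C2. A chiral bisphosphine on palladium would be needed to bias the diene face, and C2/C3 diastereomers would have to be separated. This fallback makes no compound outside the list (F0).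

Step 10. What may go wrong is hydrogen transfer to the cyclized primary radical before capture by O2, or attack of peroxyl radicals on the electron-rich alkene and arene. The fallback sets out from 14 and comes back at 16. The same aryl radical cyclization is run without oxygen, with the persistent radical TEMPO as the trap (n-Bu3SnH, TEMPO, benzene, 70 °C), to give the alkoxyamine F2. The N–O bond is then cleaved reductively (Zn, AcOH/THF/H2O, 50 °C) to free the primary alcohol 16.

Further compounds
F1 | step 5 | (3R,5Z,7E)-3-(tert-butyldimethylsilyloxy)-9-hydroxy-1,6-diiodonona-5,7-dien-4-one | OC/C=C/C(/I)=C/C(=O)[C@@H](CCI)O[Si](C)(C)C(C)(C)C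
F0 | step 9 | none | none
F2 | step 10 | (1S,6R)-6-(tert-butyldimethylsilyloxy)-3-[(2S,3R)-5-(3-hydroxypropyl)-7-methoxy-3-{[(2,2,6,6-tetramethylpiperidin-1-yl)oxy]methyl}-2,3-dihydrobenzofuran-2-yl]cyclohex-2-en-1-ol | COc1cc(CCCO)cc2c1O[C@H](C1=C[C@H](O)[C@H](O[Si](C)(C)C(C)(C)C)CC1)[C@H]2CON1C(C)(C)CCCC1(C)C
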